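**Retrosynthetic overview**
- Target ⇐ 4,5-epoxy-6-hydroxy enone: the C4–O bond comes from water opening the allylic oxirane with inversion, after a Stork–Danheiser carbonyl transposition of a methoxy-enone.
- Epoxy methoxy-enone ⇐ 3-methoxy p-quinol: hydroxyl-guided nucleophilic epoxidation makes the C5–O and C4–O bonds cis to the tertiary OH.
- p-Quinol ⇐ 4-alkyl-3-methoxyphenol: enantioselective para-hydroxylative dearomatisation (key C–O bond; sets the quaternary carbinol).
- Phenol ⇐ erucic acid + 4-bromo-3-methoxyphenol by decarboxylative sp3–sp2 coupling; the C21 chain and its Z-alkene are bought intact.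
- Rings: the six-membered carbocycle is the bought arene; the oxirane is made in step 3 and opened in step 4.

The iodoarene enantiomer that furnishes the (4R)-quinol is the one used.

**Step 1**
Reactants: 1 erucic acid [(13Z)-docos-13-enoic acid]; 2 N-hydroxyphthalimide; 3 4-bromo-3-methoxyphenol
Product: 5 4-[(12Z)-heneicos-12-en-1-yl]-3-methoxyphenol, via redox-active ester 4 (not isolated)
Conditions: N,N′-diisopropylcarbodiimide, 4-(dimethylamino)pyridine (5 mol %), CH2Cl2, rt; filter, evaporate; then 3 (1.5 equiv), NiBr2·(MeOCH2CH2OMe) (10 mol %), 4,4′-di-tert-butyl-2,2′-bipyridine (10 mol %), Zn (2 equiv), NaI (25 mol %), N,N-dimethylacetamide, 40 °C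
Reagents that add atoms: none
Why: Nickel-catalysed decarboxylative cross-electrophile coupling, in which zinc-reduced low-valent nickel fragments the ester to CO2, phthalimidate and the primary heneicosenyl radical, which is captured by the arylnickel bromide formed from 3; the conditions are non-basic, so the remote Z-alkene and the free phenol should be spectators.

**Step 2**
Reactants: 5 4-[(12Z)-heneicos-12-en-1-yl]-3-methoxyphenol
Product: 6 (4R)-4-hydroxy-4-[(12Z)-heneicos-12-en-1-yl]-3-methoxycyclohexa-2,5-dien-1-one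
Conditions: C2-symmetric 2,2′-[(2-iodo-1,3-phenylene)bis(oxy)]bis[N-(2,4,6-trimethylphenyl)propanamide] (10 mol %) of the hand that gives the (4R)-quinol 6, KHSO5 (as 2KHSO5·KHSO4·K2SO4, 1.2 equiv), MeCN/THF/H2O (3:1:1), 0 °C
Reagents that add atoms: water, O
Why: Proposed new method: KHSO5 (which does not epoxidise the isolated alkene) oxidises the iodoarene to an aryl trivalent iodine species that binds the phenol oxygen, one lactamide N–H hydrogen-bonds the 3-methoxy oxygen and so fixes which edge of the arene faces which arm while the mesityl group of the other arm covers one face of C-4, so water adds para at the alkyl-bearing carbon from the open face as the iodoarene leaves and sets the quaternary carbinol as R; the closest known reactions are iodoarene/KHSO5-catalysed hydroxylative para-dearomatisation of 4-alkylphenols to racemic p-quinols and chiral-iodoarene-catalysed enantioselective phenol dearomatisation (spirolactonisation with high selectivity, p-quinol formation with modest selectivity).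

**Step 3**
Reactants: 6 (4R)-4-hydroxy-4-[(12Z)-heneicos-12-en-1-yl]-3-methoxycyclohexa-2,5-dien-1-one
Product: 7 (1S,5R,6R)-5-hydroxy-5-[(12Z)-heneicos-12-en-1-yl]-4-methoxy-7-oxabicyclo[4.1.0]hept-3-en-2-one
Conditions: t-BuOOH (1.5 equiv, in decane), benzyltrimethylammonium hydroxide (10 mol %), THF, 0 °C
Reagents that add atoms: tert-butyl hydroperoxide, CC(C)(C)OO
Why: Weitz–Scheffer nucleophilic epoxidation, in which the hydroperoxide anion adds only to the β-carbon of the unsubstituted enone (the methoxy-bearing alkene is a deactivated vinylogous ester and the chain alkene is not electrophilic) from the face of the tertiary hydroxyl, which hydrogen-bonds the peroxide and is the smaller group beside the C21 chain, so the oxirane forms cis to OH and sets C-1 and C-6.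

**Step 4**
Reactants: 7 (1S,5R,6R)-5-hydroxy-5-[(12Z)-heneicos-12-en-1-yl]-4-methoxy-7-oxabicyclo[4.1.0]hept-3-en-2-one
Product: 10 (4S,5R,6R)-4,5,6-trihydroxy-6-[(12Z)-heneicos-12-en-1-yl]cyclohex-2-en-1-one, via epoxy diol 8 (not isolated), via epoxy enone 9 (not isolated)
Conditions: NaBH4, CeCl3·7H2O, MeOH/THF, −40 °C; evaporate; then 0.5 M H2SO4, THF/H2O (1:1), 0 °C to 40 °C
Reagents that add atoms: water, O
Why: Luche 1,2-reduction followed by Stork–Danheiser-type acid hydrolysis of the methyl enol ether and loss of water moves the carbonyl next to the quaternary carbinol, and the now allylic oxirane is opened by water in SN2 fashion at C-4 (C-5 is shielded by the adjacent quaternary centre), so inversion at C-4 gives the 4,5-trans, 5,6-cis triol.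

**Compound list**
1 | erucic acid, (13Z)-docos-13-enoic acid | CCCCCCCC/C=C\CCCCCCCCCCCC(=O)O | starting material
2 | N-hydroxyphthalimide (2-hydroxyisoindoline-1,3-dione) | ON1C(=O)c2ccccc2C1=O | starting material
3 | 4-bromo-3-methoxyphenol | COc1cc(O)ccc1Br | starting material
4 | 1,3-dioxoisoindolin-2-yl (13Z)-docos-13-enoate | CCCCCCCC/C=C\CCCCCCCCCCCC(=O)ON1C(=O)c2ccccc2C1=O | intermediate (not isolated)
5 | 4-[(12Z)-heneicos-12-en-1-yl]-3-methoxyphenol | CCCCCCCC/C=C\CCCCCCCCCCCc1ccc(O)cc1OC | intermediate
6 | (4R)-4-hydroxy-4-[(12Z)-heneicos-12-en-1-yl]-3-methoxycyclohexa-2,5-dien-1-one | CCCCCCCC/C=C\CCCCCCCCCCC[C@]1(O)C(OC)=CC(=O)C=C1 | intermediate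
7 | (1S,5R,6R)-5-hydroxy-5-[(12Z)-heneicos-12-en-1-yl]-4-methoxy-7-oxabicyclo[4.1.0]hept-3-en-2-one, oxirane cis to the tertiary OH | CCCCCCCC/C=C\CCCCCCCCCCC[C@]1(O)C(OC)=CC(=O)[C@H]2O[C@@H]12 | intermediate
8 | (1R,2R,6R)-2-[(12Z)-heneicos-12-en-1-yl]-3-methoxy-7-oxabicyclo[4.1.0]hept-3-ene-2,5-diol, both C-5 epimers | CCCCCCCC/C=C\CCCCCCCCCCC[C@]1(O)C(OC)=CC(O)[C@H]2O[C@@H]12 | intermediate (not isolated)
9 | (1R,2R,6R)-2-hydroxy-2-[(12Z)-heneicos-12-en-1-yl]-7-oxabicyclo[4.1.0]hept-4-en-3-one, oxirane cis to OH | CCCCCCCC/C=C\CCCCCCCCCCC[C@]1(O)C(=O)C=C[C@H]2O[C@@H]12 | intermediate (not isolated)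
10 | (4S,5R,6R)-4,5,6-trihydroxy-6-[(12Z)-heneicos-12-en-1-yl]cyclohex-2-en-1-one | CCCCCCCC/C=C\CCCCCCCCCCC[C@]1(O)C(=O)C=C[C@H](O)[C@H]1O | target

**Step count and risks**
Total step count: 4. Longest linear sequence: 4 steps (1 to 10).

The three steps most likely to fail:

Step 1. The aryl bromide is electron-rich and ortho-substituted and carries a free phenol, so oxidative addition may lag behind radical formation and give reduced or dimerised chain. The fallback sets out from 3 and from 4 (then isolated by crystallisation) and comes back at 5. Compound 3 is silylated (t-BuMe2SiCl, imidazole, DMF) to (4-bromo-3-methoxyphenoxy)(tert-butyl)dimethylsilane F1. Bromine–lithium exchange (n-BuLi, THF, −78 °C) gives [4-(tert-butyldimethylsilyloxy)-2-methoxyphenyl]lithium F2, which ZnCl2 converts into [4-(tert-butyldimethylsilyloxy)-2-methoxyphenyl]zinc chloride F3. Nickel-catalysed decarboxylative Negishi coupling of F3 with 4 (NiCl2·(MeOCH2CH2OMe), 4,4′-di-tert-butyl-2,2′-bipyridine, THF/DMF, rt) gives tert-butyl{4-[(12Z)-heneicos-12-en-1-yl]-3-methoxyphenoxy}dimethylsilane F4, and Bu4NF in THF releases 5.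

Step 2 (the proposed new step). Induction at the para carbon, remote from iodine, may be weak in aqueous medium, and over-oxidation of the catalyst to pentavalent iodine could divert material to ortho-oxygenation. The fallback uses known chemistry, sets out from 5 and comes back at 6. PhI(OAc)2 in MeCN/H2O at 0 °C (the standard racemic p-quinol synthesis) gives the racemate, that is 6 together with (4S)-4-hydroxy-4-[(12Z)-heneicos-12-en-1-yl]-3-methoxycyclohexa-2,5-dien-1-one F5. F5 is removed by preparative HPLC on an amylose tris(3,5-dimethylphenylcarbamate) phase, and 6 is carried on.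

Step 4. In the one-pot acid cascade the oxirane may open at the wrong carbon, or the triol may dehydrate on prolonged heating. The fallback sets out from 9 and comes back at 10. The acid treatment is stopped at 0 °C and 9 is isolated. The oxirane is then opened under hydroxyl-directed control: Ti(OiPr)4 and PhCO2H in CH2Cl2 deliver benzoate to C-3 of the 2,3-epoxy alcohol unit (C-4 of the enone) with inversion, giving (1S,5R,6R)-5,6-dihydroxy-5-[(12Z)-heneicos-12-en-1-yl]-4-oxocyclohex-2-en-1-yl benzoate F6. K2CO3 in MeOH at 0 °C removes the benzoate to give 10.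

**Further compounds**
F1 | step 1 | (4-bromo-3-methoxyphenoxy)(tert-butyl)dimethylsilane | COc1cc(O[Si](C)(C)C(C)(C)C)ccc1Br
F2 | step 1 | [4-(tert-butyldimethylsilyloxy)-2-methoxyphenyl]lithium | [Li]c1ccc(O[Si](C)(C)C(C)(C)C)cc1OC
F3 | step 1 | [4-(tert-butyldimethylsilyloxy)-2-methoxyphenyl]zinc chloride | Cl[Zn]c1ccc(O[Si](C)(C)C(C)(C)C)cc1OC
F4 | step 1 | tert-butyl{4-[(12Z)-heneicos-12-en-1-yl]-3-methoxyphenoxy}dimethylsilane | CCCCCCCC/C=C\CCCCCCCCCCCc1ccc(O[Si](C)(C)C(C)(C)C)cc1OC
F5 | step 2 | (4S)-4-hydroxy-4-[(12Z)-heneicos-12-en-1-yl]-3-methoxycyclohexa-2,5-dien-1-one | CCCCCCCC/C=C\CCCCCCCCCCC[C@@]1(O)C(OC)=CC(=O)C=C1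
F6 | step 4 | (1S,5R,6R)-5,6-dihydroxy-5-[(12Z)-heneicos-12-en-1-yl]-4-oxocyclohex-2-en-1-yl benzoate | CCCCCCCC/C=C\CCCCCCCCCCC[C@]1(O)C(=O)C=C[C@H](OC(=O)c2ccccc2)[C@H]1O
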